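**Retrosynthetic overview**
1. Target ⇐ its octaacetate by lipase-catalysed global deacetylation (last step); octaacetate ⇐ aryl bromide heptaacetate + 4-acetoxystyrene (Mizoroki–Heck), so the stilbene is made only after all Lewis-acid chemistry.
2. Ring 1 (the dihydrobenzofuran carrying the stilbene, formed second) ⇐ diaryl ketone hydrazone: MnO2 to the diaryldiazomethane, Rh2(R-PTAD)4 carbene C–H insertion into a 4-methoxybenzyl ether (cis), then acid epimerisation at C2 (trans).
3. That hydrazone ⇐ ring-2 aryl bromide (Br/Li exchange) + a 2,6-dioxygenated 4-bromobenzaldehyde, then oxidation and condensation.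
4. Ring 2 (the catechol-bearing dihydrobenzofuran, formed first; first stereocentres) ⇐ the analogous hydrazone with Rh2(S-PTAD)4, made from a second such aldehyde + 3,5-dimethoxyphenyl Grignard.
5. Both aldehydes ⇐ 4-bromo-2-hydroxy-6-methoxybenzaldehyde by O-benzylation.

Assumption: Rh2(S-PTAD)4 (dirhodium tetrakis[(S)-(1-adamantyl)(phthalimido)acetate]) is taken to give the (3S) carbene-carbon centre and Rh2(R-PTAD)4 the (3R) one; if the sense of induction is the reverse, the two catalyst antipodes are exchanged and nothing else changes.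

**Route**

Step 1
Reactants: 1 4-bromo-2,6-dimethoxybenzaldehyde
Product: 2 4-bromo-2-hydroxy-6-methoxybenzaldehyde
Conditions: BCl3 (1.1 equiv), CH2Cl2, −78 → 0 °C; H2O
Reagents that add atoms: none
Why: Chelation-controlled Lewis-acid ether cleavage, in which boron bound to the aldehyde oxygen removes one of the two equivalent ortho methyl groups and the resulting aryloxyboron chelate protects the second.

Step 2
Reactants: 2 4-bromo-2-hydroxy-6-methoxybenzaldehyde; 3 4-(bromomethyl)-1,2-dimethoxybenzene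
Product: 4 4-bromo-2-[(3,4-dimethoxyphenyl)methoxy]-6-methoxybenzaldehyde
Conditions: K2CO3, DMF, 50 °C
Reagents that add atoms: none
Why: Williamson ether synthesis of an acidic salicylaldehyde phenol with a reactive benzylic bromide, installing the CH2 that later becomes C2 of ring 2.

Step 3
Reactants: 2 4-bromo-2-hydroxy-6-methoxybenzaldehyde; 5 1-(chloromethyl)-4-methoxybenzene
Product: 6 4-bromo-2-methoxy-6-[(4-methoxyphenyl)methoxy]benzaldehyde
Conditions: K2CO3, KI (cat.), DMF, 60 °C
Reagents that add atoms: none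
Why: Williamson ether synthesis (iodide-catalysed), installing the CH2 that later becomes C2 of ring 1.

Step 4
Reactants: 4 4-bromo-2-[(3,4-dimethoxyphenyl)methoxy]-6-methoxybenzaldehyde; 7 1-bromo-3,5-dimethoxybenzene
Product: 9 rac-[4-bromo-2-{(3,4-dimethoxyphenyl)methoxy}-6-methoxyphenyl](3,5-dimethoxyphenyl)methanol, via 3,5-dimethoxyphenylmagnesium bromide 8 (not isolated)
Conditions: Mg, I2 (cat.), THF, reflux; then 4, THF, −40 → 0 °C; sat. aq NH4Cl
Reagents that add atoms: none
Why: Grignard 1,2-addition to the aldehyde, which is far faster than any exchange at the aryl bromide; the carbinol centre is racemic and is destroyed in the next step.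

Step 5
Reactants: 9 rac-[4-bromo-2-{(3,4-dimethoxyphenyl)methoxy}-6-methoxyphenyl](3,5-dimethoxyphenyl)methanol
Product: 10 [4-bromo-2-{(3,4-dimethoxyphenyl)methoxy}-6-methoxyphenyl](3,5-dimethoxyphenyl)methanone
Conditions: DMP (1.5 equiv), pyridine, CH2Cl2, 0 °C → rt
Reagents that add atoms: none
Why: Dess–Martin oxidation of a hindered, acid-sensitive benzhydrol under buffered conditions that leave the benzylic ether and aryl bromide untouched.

Step 6
Reactants: 10 [4-bromo-2-{(3,4-dimethoxyphenyl)methoxy}-6-methoxyphenyl](3,5-dimethoxyphenyl)methanone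
Product: 11 hydrazone of 10 (N-unsubstituted; E/Z mixture)
Conditions: N2H4·H2O (20 equiv), AcOH (cat.), n-BuOH, 110 °C, sealed tube
Reagents that add atoms: hydrazine (as the monohydrate), NN
Why: Acid-catalysed hydrazone condensation driven by a large excess of hydrazine, which also suppresses azine formation.

Step 7
Reactants: 11 hydrazone of 10
Product: 13 (2R,3S)-6-bromo-2-(3,4-dimethoxyphenyl)-3-(3,5-dimethoxyphenyl)-4-methoxy-2,3-dihydro-1-benzofuran (cis), via diazo compound 12 (not isolated)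
Conditions: MnO2 (8 equiv), CH2Cl2, 0 °C; filter; then Rh2(S-PTAD)4 (1 mol %), MeCN, 0 °C → rt
Reagents that add atoms: none
Why: MnO2 dehydrogenates the hydrazone to the diaryldiazomethane, and the chiral dirhodium carboxylate then effects an enantioselective intramolecular 1,5 C–H insertion of the donor/donor carbene into the activated benzylic ether C–H (much faster than into OCH3), setting C3 (S) and C2 (R) together as the cis isomer.

Step 8
Reactants: 13 (2R,3S)-6-bromo-2-(3,4-dimethoxyphenyl)-3-(3,5-dimethoxyphenyl)-4-methoxy-2,3-dihydro-1-benzofuran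
Product: 14 (2S,3S)-6-bromo-2-(3,4-dimethoxyphenyl)-3-(3,5-dimethoxyphenyl)-4-methoxy-2,3-dihydro-1-benzofuran (trans)
Conditions: TFA (10 equiv), CH2Cl2 (0.02 M), 0 °C → rt
Reagents that add atoms: none
Why: Acid-mediated epimerisation by reversible heterolysis of the benzylic C2–O bond (cation stabilised by the para-methoxy group) and reclosure to the thermodynamically preferred trans isomer, so C2 becomes S while C3 is not touched.

Step 9
Reactants: 14 (2S,3S)-6-bromo-2-(3,4-dimethoxyphenyl)-3-(3,5-dimethoxyphenyl)-4-methoxy-2,3-dihydro-1-benzofuran; 6 4-bromo-2-methoxy-6-[(4-methoxyphenyl)methoxy]benzaldehyde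
Product: 16 [4-bromo-2-methoxy-6-{(4-methoxyphenyl)methoxy}phenyl][(2S,3S)-2-(3,4-dimethoxyphenyl)-3-(3,5-dimethoxyphenyl)-4-methoxy-2,3-dihydro-1-benzofuran-6-yl]methanol (both carbinol epimers), via aryllithium 15 (not isolated)
Conditions: n-BuLi (1.05 equiv), THF, −78 °C, 15 min; then 6, −78 → −40 °C; sat. aq NH4Cl
Reagents that add atoms: none
Why: Bromine–lithium exchange at −78 °C outruns deprotonation at C3, and the aryllithium adds to the aldehyde of 6 much faster than it exchanges with the bromide of 6; the mixed carbinol centre is removed in the next step.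

Step 10
Reactants: 16 the carbinol from step 9
Product: 17 [4-bromo-2-methoxy-6-{(4-methoxyphenyl)methoxy}phenyl][(2S,3S)-2-(3,4-dimethoxyphenyl)-3-(3,5-dimethoxyphenyl)-4-methoxy-2,3-dihydro-1-benzofuran-6-yl]methanone
Conditions: DMP (1.5 equiv), pyridine, CH2Cl2, 0 °C → rt
Reagents that add atoms: none
Why: Dess–Martin oxidation converges both carbinol epimers to one ketone without touching the dihydrobenzofuran stereocentres.

Step 11
Reactants: 17 the ketone from step 10
Product: 18 hydrazone of 17 (N-unsubstituted; E/Z mixture)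
Conditions: N2H4·H2O (20 equiv), AcOH (cat.), n-BuOH, 110 °C, sealed tube
Reagents that add atoms: hydrazine (as the monohydrate), NN
Why: Hydrazone condensation as in step 6; the trans ring 2 is already the thermodynamic isomer and is stable to these conditions.

Step 12
Reactants: 18 hydrazone of 17
Product: 20 (2S,3R)-6-bromo-3-[(2S,3S)-2-(3,4-dimethoxyphenyl)-3-(3,5-dimethoxyphenyl)-4-methoxy-2,3-dihydro-1-benzofuran-6-yl]-4-methoxy-2-(4-methoxyphenyl)-2,3-dihydro-1-benzofuran (ring 1 cis; ring 2 trans), via diazo compound 19 (not isolated)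
Conditions: MnO2 (8 equiv), CH2Cl2, 0 °C; filter; then Rh2(R-PTAD)4 (1 mol %), MeCN, 0 °C → rt
Reagents that add atoms: none
Why: The same hydrazone oxidation and rhodium-carbene 1,5 C–H insertion, now into the 4-methoxybenzyl ether, with the enantiomeric catalyst setting C3 (R) and C2 (S) of ring 1 under catalyst control because the ring-2 stereocentres are remote from the carbene.

Step 13
Reactants: 20 the ring-1-cis compound from step 12
Product: 21 (2R,3R)-6-bromo-3-[(2S,3S)-2-(3,4-dimethoxyphenyl)-3-(3,5-dimethoxyphenyl)-4-methoxy-2,3-dihydro-1-benzofuran-6-yl]-4-methoxy-2-(4-methoxyphenyl)-2,3-dihydro-1-benzofuran (both rings trans)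
Conditions: TFA (10 equiv), CH2Cl2 (0.02 M), 0 °C → rt
Reagents that add atoms: none
Why: Acid-mediated C2 epimerisation of ring 1 by reversible benzylic C–O heterolysis to the trans isomer (C2 becomes R, C3 stays R), while ring 2 is already at its trans equilibrium.

Step 14
Reactants: 21 the heptamethyl ether from step 13
Product: 22 4-[(2S,3S)-6-[(2R,3R)-6-bromo-4-hydroxy-2-(4-hydroxyphenyl)-2,3-dihydro-1-benzofuran-3-yl]-3-(3,5-dihydroxyphenyl)-4-hydroxy-2,3-dihydro-1-benzofuran-2-yl]benzene-1,2-diol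
Conditions: BBr3 (21 equiv), CH2Cl2, −78 °C → rt; H2O, 0 °C
Reagents that add atoms: none
Why: Lewis-acid cleavage of all seven aryl methyl ethers before any acid-sensitive stilbene is present; any transient opening of a benzylic C2–O bond recloses to the trans rings on work-up.

Step 15
Reactants: 22 the heptaphenol from step 14
Product: 23 heptaacetate of 22 (all seven phenols as acetates)
Conditions: Ac2O, pyridine, DMAP (cat.), rt
Reagents that add atoms: acetic anhydride, CC(=O)OC(C)=O
Why: Nucleophilic-catalysed acylation gives a stable, chromatographable polyacetate that protects the catechol and the phenols during the palladium step.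

Step 16
Reactants: 23 heptaacetate of 22; 24 4-ethenylphenyl acetate
Product: 25 octaacetate of the target, with the (E)-2-(4-acetoxyphenyl)ethenyl group at C6 of ring 1
Conditions: Pd(OAc)2 (5 mol %), P(o-tol)3 (15 mol %), Et3N, MeCN, 90 °C, sealed tube
Reagents that add atoms: none
Why: Mizoroki–Heck coupling of the unhindered aryl bromide at the terminal alkene carbon gives the E-stilbene by syn β-hydride elimination; stray loss of an acetate is harmless because all are removed next.

Step 17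
Reactants: 25 octaacetate of the target
Product: 26 4-[(2S,3S)-3-(3,5-dihydroxyphenyl)-4-hydroxy-6-[(2R,3R)-4-hydroxy-2-(4-hydroxyphenyl)-6-[(E)-2-(4-hydroxyphenyl)ethenyl]-2,3-dihydro-1-benzofuran-3-yl]-2,3-dihydro-1-benzofuran-2-yl]benzene-1,2-diol (target)
Conditions: immobilised Candida antarctica lipase B (a lipase), n-BuOH (40 equiv), MTBE/2-MeTHF, 45 °C; filter
Reagents that add atoms: none
Why: Lipase-catalysed transesterification (acyl-enzyme transfer of each aryl acetate to butanol) frees all eight phenols at neutral pH, avoiding base-induced quinone-methide ring opening and catechol autoxidation and touching no stereocentre.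

**Compound list**
1 | 4-bromo-2,6-dimethoxybenzaldehyde | COc1cc(Br)cc(OC)c1C=O | starting material
2 | 4-bromo-2-hydroxy-6-methoxybenzaldehyde | COc1cc(Br)cc(O)c1C=O | intermediate
3 | 4-(bromomethyl)-1,2-dimethoxybenzene | COc1ccc(CBr)cc1OC | starting material
4 | 4-bromo-2-[(3,4-dimethoxyphenyl)methoxy]-6-methoxybenzaldehyde | COc1cc(Br)cc(OCc2ccc(OC)c(OC)c2)c1C=O | intermediate
5 | 1-(chloromethyl)-4-methoxybenzene | COc1ccc(CCl)cc1 | starting material
6 | 4-bromo-2-methoxy-6-[(4-methoxyphenyl)methoxy]benzaldehyde | COc1cc(Br)cc(OCc2ccc(OC)cc2)c1C=O | intermediate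
7 | 1-bromo-3,5-dimethoxybenzene | COc1cc(Br)cc(OC)c1 | starting material
8 | 3,5-dimethoxyphenylmagnesium bromide (not isolated) | COc1cc(OC)cc([Mg]Br)c1 | intermediate
9 | rac-[4-bromo-2-{(3,4-dimethoxyphenyl)methoxy}-6-methoxyphenyl](3,5-dimethoxyphenyl)methanol | COc1cc(OC)cc(c1)C(O)c1c(OC)cc(Br)cc1OCc1ccc(OC)c(OC)c1 | intermediate
10 | [4-bromo-2-{(3,4-dimethoxyphenyl)methoxy}-6-methoxyphenyl](3,5-dimethoxyphenyl)methanone | COc1cc(OC)cc(c1)C(=O)c1c(OC)cc(Br)cc1OCc1ccc(OC)c(OC)c1 | intermediate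
11 | hydrazone of 10 | COc1cc(OC)cc(c1)C(=NN)c1c(OC)cc(Br)cc1OCc1ccc(OC)c(OC)c1 | intermediate
12 | 5-bromo-2-[diazo(3,5-dimethoxyphenyl)methyl]-1-[(3,4-dimethoxyphenyl)methoxy]-3-methoxybenzene (not isolated) | COc1cc(OC)cc(c1)C(=[N+]=[N-])c1c(OC)cc(Br)cc1OCc1ccc(OC)c(OC)c1 | intermediate
13 | (2R,3S)-6-bromo-2-(3,4-dimethoxyphenyl)-3-(3,5-dimethoxyphenyl)-4-methoxy-2,3-dihydro-1-benzofuran (cis) | Brc1cc(OC)c2c(c1)O[C@@H](c1ccc(OC)c(OC)c1)[C@H]2c1cc(OC)cc(OC)c1 | intermediate
14 | (2S,3S)-6-bromo-2-(3,4-dimethoxyphenyl)-3-(3,5-dimethoxyphenyl)-4-methoxy-2,3-dihydro-1-benzofuran (trans) | Brc1cc(OC)c2c(c1)O[C@H](c1ccc(OC)c(OC)c1)[C@H]2c1cc(OC)cc(OC)c1 | intermediate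
15 | 6-lithio analogue of 14 (not isolated) | [Li]c1cc(OC)c2c(c1)O[C@H](c1ccc(OC)c(OC)c1)[C@H]2c1cc(OC)cc(OC)c1 | intermediate
16 | [4-bromo-2-methoxy-6-{(4-methoxyphenyl)methoxy}phenyl][(2S,3S)-2-(3,4-dimethoxyphenyl)-3-(3,5-dimethoxyphenyl)-4-methoxy-2,3-dihydro-1-benzofuran-6-yl]methanol (carbinol epimers) | COc1cc(Br)cc(OCc2ccc(OC)cc2)c1C(O)c1cc(OC)c2c(c1)O[C@H](c1ccc(OC)c(OC)c1)[C@H]2c1cc(OC)cc(OC)c1 | intermediate
17 | corresponding methanone | COc1cc(Br)cc(OCc2ccc(OC)cc2)c1C(=O)c1cc(OC)c2c(c1)O[C@H](c1ccc(OC)c(OC)c1)[C@H]2c1cc(OC)cc(OC)c1 | intermediate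
18 | hydrazone of 17 | COc1cc(Br)cc(OCc2ccc(OC)cc2)c1C(=NN)c1cc(OC)c2c(c1)O[C@H](c1ccc(OC)c(OC)c1)[C@H]2c1cc(OC)cc(OC)c1 | intermediate
19 | diazo compound from 18 (not isolated) | COc1cc(Br)cc(OCc2ccc(OC)cc2)c1C(=[N+]=[N-])c1cc(OC)c2c(c1)O[C@H](c1ccc(OC)c(OC)c1)[C@H]2c1cc(OC)cc(OC)c1 | intermediate
20 | (2S,3R)-6-bromo-3-[(2S,3S)-2-(3,4-dimethoxyphenyl)-3-(3,5-dimethoxyphenyl)-4-methoxy-2,3-dihydro-1-benzofuran-6-yl]-4-methoxy-2-(4-methoxyphenyl)-2,3-dihydro-1-benzofuran (ring 1 cis) | Brc1cc(OC)c2c(c1)O[C@H](c1ccc(OC)cc1)[C@@H]2c1cc(OC)c2c(c1)O[C@H](c1ccc(OC)c(OC)c1)[C@H]2c1cc(OC)cc(OC)c1 | intermediate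
21 | (2R,3R) isomer of 20 at ring 1 (both rings trans) | Brc1cc(OC)c2c(c1)O[C@@H](c1ccc(OC)cc1)[C@@H]2c1cc(OC)c2c(c1)O[C@H](c1ccc(OC)c(OC)c1)[C@H]2c1cc(OC)cc(OC)c1 | intermediate
22 | 4-[(2S,3S)-6-[(2R,3R)-6-bromo-4-hydroxy-2-(4-hydroxyphenyl)-2,3-dihydro-1-benzofuran-3-yl]-3-(3,5-dihydroxyphenyl)-4-hydroxy-2,3-dihydro-1-benzofuran-2-yl]benzene-1,2-diol | Brc1cc(O)c2c(c1)O[C@@H](c1ccc(O)cc1)[C@@H]2c1cc(O)c2c(c1)O[C@H](c1ccc(O)c(O)c1)[C@H]2c1cc(O)cc(O)c1 | intermediate
23 | heptaacetate of 22 | Brc1cc(OC(C)=O)c2c(c1)O[C@@H](c1ccc(OC(C)=O)cc1)[C@@H]2c1cc(OC(C)=O)c2c(c1)O[C@H](c1ccc(OC(C)=O)c(OC(C)=O)c1)[C@H]2c1cc(OC(C)=O)cc(OC(C)=O)c1 | intermediate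
24 | 4-ethenylphenyl acetate | CC(=O)Oc1ccc(C=C)cc1 | starting material
25 | octaacetate of the target | CC(=O)Oc1ccc(/C=C/c2cc(OC(C)=O)c3c(c2)O[C@@H](c2ccc(OC(C)=O)cc2)[C@@H]3c2cc(OC(C)=O)c3c(c2)O[C@H](c2ccc(OC(C)=O)c(OC(C)=O)c2)[C@H]3c2cc(OC(C)=O)cc(OC(C)=O)c2)cc1 | intermediate
26 | CNP0107857.3, ring 1 (2R,3R), ring 2 (2S,3S), E-alkene | Oc1ccc(/C=C/c2cc(O)c3c(c2)O[C@@H](c2ccc(O)cc2)[C@@H]3c2cc(O)c3c(c2)O[C@H](c2ccc(O)c(O)c2)[C@H]3c2cc(O)cc(O)c2)cc1 | target

**Step count and risks**
Total steps: 17. Longest linear sequence: 16 steps (1 → 2 → 4 → 9 → 10 → 11 → 13 → 14 → 16 → 17 → 18 → 20 → 21 → 22 → 23 → 25 → 26); step 3 is the only side branch.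

Step 6 (and its repeat, step 11): the ketone carbon sits between two ortho alkoxy groups, so the condensation with hydrazine may stall. The fallback sets out from ketone 10 and comes back at hydrazone 11. Ketone 10 is thionated with Lawesson's reagent (toluene, 100 °C) to [4-bromo-2-{(3,4-dimethoxyphenyl)methoxy}-6-methoxyphenyl](3,5-dimethoxyphenyl)methanethione F1. Its much more electrophilic C=S carbon takes up hydrazine hydrate at room temperature (EtOH/THF) with loss of H2S to give 11. The same detour serves 17 → 18.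

Step 7 (and its repeat, step 12): a carbene flanked by two ortho oxygens is more hindered than the usual substrates for this insertion, so yield or enantiomeric excess may fall short. The fallback sets out from ketone 10 and comes back at the cis compound 13. Ketone 10 is treated with the phosphazene base P4-t-Bu (benzene, 90 °C); the benzylic ether carbanion adds to the ketone and water is lost to give 6-bromo-2-(3,4-dimethoxyphenyl)-3-(3,5-dimethoxyphenyl)-4-methoxy-1-benzofuran F2. The furan C2=C3 bond of F2 is then hydrogenated cis-selectively and enantioselectively (H2, 60 bar, chiral ruthenium N-heterocyclic-carbene catalyst made from [Ru(cod)(2-methylallyl)2], SINpEt·HBF4 and KOt-Bu, with the ligand enantiomer that gives (2R,3S)-13 found in a two-run screen). This delivers 13, which continues into step 8; the selectivity of this hydrogenation on a 2,3-diaryl substrate is itself unproven.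

Step 17: the two acetates at C4 of each benzofuran are hindered and the lipase may leave partially acetylated material. The fallback sets out from bromide 21 and comes back at the target 26. Bromide 21 is coupled with 4-methoxystyrene (Pd(OAc)2, P(o-tol)3, Et3N, DMF, 100 °C) to the octamethyl ether of the target F3, which is demethylated in one operation with BBr3 (CH2Cl2, −78 °C → rt) to 26.

**Further compounds**
F1 | step 6 | [4-bromo-2-{(3,4-dimethoxyphenyl)methoxy}-6-methoxyphenyl](3,5-dimethoxyphenyl)methanethione | COc1cc(OC)cc(c1)C(=S)c1c(OC)cc(Br)cc1OCc1ccc(OC)c(OC)c1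
F2 | step 7 | 6-bromo-2-(3,4-dimethoxyphenyl)-3-(3,5-dimethoxyphenyl)-4-methoxy-1-benzofuran | COc1cc(Br)cc2oc(-c3ccc(OC)c(OC)c3)c(-c3cc(OC)cc(OC)c3)c12
F3 | step 17 | octamethyl ether of the target | COc1ccc(/C=C/c2cc(OC)c3c(c2)O[C@@H](c2ccc(OC)cc2)[C@@H]3c2cc(OC)c3c(c2)O[C@H](c2ccc(OC)c(OC)c2)[C@H]3c2cc(OC)cc(OC)c2)cc1
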